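4 questions stand on these flasks: which one ends highest in target, and how much target each holds at the end.

| flask | substrate | partner | protic impurity | temperature | remark | time |
|---|---|---|---|---|---|---|
| noon | 2 mM | 3 mM | 0.30 mM | −15 °C | run made earlier |  |
| winter | 2 mM | 3 mM | 0.45 mM | 20 °C | run made earlier |  |
| Sunday's | 2.0 mM | 3.00 mM | 0.600 mM | 50 °C |  | 2.0 min |
| Saturday's | 2.0 mM | 3.00 mM | 0.600 mM | 20 °C |  | 2.0 min |
| Wednesday's | 2.0 mM | 3.00 mM | 0.600 mM | −10 °C |  | 2.0 min |

| run | time / min | target / % | substrate / % |
|---|---|---|---|
| noon | 15.0 | 0 | 99.1 |
| noon | 30.0 | 0 | 99.7 |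
| noon | 50.0 | 0.7 | 98.8 |
| noon | 60.0 | 1.0 | 98.8 |
| winter | 0.833 | 0 | 97.2 |
| winter | 2.00 | 0.7 | 92.4 |
| winter | 4.00 | 2.6 | 86.5 |
| winter | 12.0 | 9.4 | 65.2 |

(standard deviation of a reading: 0.5 percentage points)

- the analysis behind the earlier runs scatters by 0.5 percentage points, standard deviation

1. the flask that comes out highest in amount of target, in percent of the substrate charged, or "all alike" when all lie within 1.5 percentage points (Sunday's / Saturday's / Wednesday's / all alike)
2. target at the end, in percent of the substrate charged, Sunday's
3. target at the end, in percent of the substrate charged, Saturday's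
4. target at the end, in percent of the substrate charged, Wednesday's

The winter run holds two numbers that seem not to go together: after 12.0 min substrate is down by 34.8 % of its charge, yet target stands at 9.4 %. The early readings clear this up only in part. From 2.00 min to 4.00 min the time doubles and target reads 3.71-fold, but the lower reading is 0.7 % with a scatter of 0.5 percentage points, so that ratio is loose and doesn't show a square law. What the readings do show is target trailing the loss: at 2.00 min it reads 0.7 % against 7.60 % of substrate lost. We read this as an induction period, with target fed through something in between, and treat early target as a small correction to the substrate lost.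

As a working assumption, not a finding, we write early target, as a fraction of the charge, as the square of time over a rise time. The winter run gives 24.8 min and the noon run, on a reading close to its scatter, gives 600 min. Taking the logarithm of the rise time as straight in inverse absolute temperature, Sunday's rise time, the time in which the square law would reach the whole charge, is 2.80 min.

Our reckoning gives 51.0 % for Sunday's, 0.650 % for Saturday's and 0.00306 % for Wednesday's. The law already overshoots the winter run at 12.0 min, with 23.4 % against the reading, so we hold Sunday's figure as an upper mark.

The forecast names Sunday's, with 10 %, 0.6 % and 0.05 %, and says of the hot flask: “That leaves about 10% target in 2 min, uncertain.” For Sunday's it stands under our mark.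

The flasks give 32.9 % for Sunday's, 1.03 % for Saturday's and 0 % for Wednesday's, so Sunday's comes out highest.

    partner ⇌ dormant form (K = 0.670, k = 0.0980 s⁻¹, Ea = 82.0 kJ mol⁻¹, ΔH = −44.0 kJ mol⁻¹)
    partner + protic impurity → quenched reagent (k = 23.0 M⁻¹ s⁻¹, Ea = 47.0 kJ mol⁻¹)
    substrate ⇌ reactive form (K = 1.10, k = 0.0180 s⁻¹, Ea = 89.0 kJ mol⁻¹, ΔH = −55.0 kJ mol⁻¹)
    partner + reactive form ⇌ target (K = 1600 M⁻¹, k = 12.0 M⁻¹ s⁻¹, Ea = 56.0 kJ mol⁻¹, ΔH = −34.0 kJ mol⁻¹)
    (constants at 50 °C)

At the end of Sunday's, reactive form holds 31.4 % of the substrate charged beside that target. Sunday's rise time put 51.0 % on this flask, above what it gives. Stopped at 30 s, the same flask gets 3.19 % from the rise time, and the computed result is 8.62 %, above the square law.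

(The runs are calculated for substances that don't exist, and the scatter is random.)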